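1. I decided to put the flasks on one scale, the charge of starting material multiplied by the time, which I called the dose, since product rose in an S in both earlier runs, the shape of autocatalysis, and if product makes product, a flask with a larger charge should run the same curve in proportionally less time.

| setting | alder | cedar | north-west | north |
|---|---|---|---|---|
| starting material | 22 mM | 51 mM | 32 mM | 60 mM |
| remark | run made earlier | run made earlier |  |  |
| time |  |  | 20 d | 5.0 d |

| run | time / d | product / % | starting material / % |
|---|---|---|---|
| alder | 4.00 | 0.7 | 83.1 |
| alder | 8.00 | 7.2 | 69.8 |
| alder | 10.0 | 19.4 | 55.9 |
| alder | 15.0 | 69.5 | 13.5 |
| cedar | 1.04 | 0.8 | 94.4 |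
| cedar | 2.50 | 1.1 | 87.2 |
| cedar | 6.00 | 62.5 | 21.1 |
| cedar | 15.0 | 93.9 | 0.4 |

(standard deviation of a reading: 1 percentage point)

- which one finishes higher in amount of product, in percent of the starting material charged ("neither" within 2 percentage points) (north-west / north / neither)
- amount of product at the end, in percent of the starting material charged, north-west
- amount of product at the end, in percent of the starting material charged, north

- the earlier runs were read with a standard deviation of 1 percentage point

2. For the zero of the scale I took the symmetric point, where the fraction of the charge that is product equals the fraction that is not, so that the logarithm of their ratio is zero. In the alder run that logarithm went from −1.42 at 10.0 d to 0.824 at 15.0 d, so I read its slope against the dose as 0.851 M⁻¹ h⁻¹ and its zero at a dose of 417 M·min.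

3. But the alder run by itself did not test the scale, so I took the cedar reading at 6.00 d, whose logarithm is 0.511, and the alder slope put the zero for the cedar run at 405 M·min. I carried the mean, 411 M·min, as the half-way dose, the charge times time at which, as read from these two runs, a flask stands at the symmetric point.

4. The north flask had a dose of 432 M·min, past that point, and the curve gave it 57.4 % product. My doubt was how close 432 M·min lay to 411 M·min, but with the zero of the alder run the figure was 55.3 % and with that of the cedar run 59.5 %, and I took the estimate between them.

5. For the north-west flask, at a dose of 922 M·min, the curve gave 99.9 %, which I did not believe, since cedar read 93.9 % at the larger dose of 1100 M·min and the alder balance at 10.0 d lacked 24.7 % of the charge. So I kept the cedar reading as my figure for north-west, which is higher than my north figure.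

6. The forecast also chose north-west, with 93 % for north-west and 38 % for north, a flask it placed “just before the midpoint”, whereas I placed north just past it.

7. The flasks gave 95.0 % for north-west and 59.0 % for north, so north-west finished higher.

    starting material + product → 2 product (k = 1.50 M⁻¹ h⁻¹)
    starting material → product (k = 1.20 × 10⁻⁵ h⁻¹)
    starting material ⇌ dormant form (K = 0.400, k = 0.00270 h⁻¹)

At 5.00 d the north flask also held 16.3 % of its charge as dormant form beside 24.8 % of starting material. The north-west flask stopped at 8.0 d had a dose of 369 M·min, below the half-way dose, and the same slope gave 35.4 % product for it; that flask held 35.1 %.

Readings and results were generated by integration with made-up constants, and the scatter is random.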